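## Structural features

The target is a 2,3-dihydrobenzofuran in which benzene ring A is fused through C3a and C7a to a five-membered ring made of O1, C2 and C3. Ring A is a fully differentiated phloroglucinol: oxygen sits on C4 (OH), C6 (OH) and C7a (the ring oxygen O1), C7 carries hydrogen, and C5, between the two hydroxyls, carries an (E)-4-hydroxycinnamoyl group, so rings A and B together form a 2',6'-dihydroxychalcone. The only stereocentre is C2 (S), which bears a 2-hydroxypropan-2-yl group; it has no stereogenic neighbour, so its configuration must come from a reagent or catalyst. The fragile parts are the enone flanked by two ortho phenols (oxa-Michael closure to a flavanone in acid or base, E/Z isomerisation in light), the tertiary alcohol next to the ring oxygen (dehydration or ring expansion in strong acid) and the electron-rich ring A. The real difficulty is twofold: absolute control of an isolated stereocentre, and regiocontrol on ring A, where the dihydrofuran must be fused across C3a/C7a and the acyl group must sit on C5 and not on C7. The key step uses the fact that C2 is the single atom bridging C3 and O1, which hang on the adjacent ring A carbons C3a and C7a: the unit O1–C7a–C3a–C3 is an ortho-quinone methide of ring A, and C2, with an ester as latent carbinol, can be added as a one-carbon ylide.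

## Logic of the disconnections

**16 to 15.** Only protecting groups are removed: the three phenolic O–H bonds of 16 are traced back to three O–CH2 acetal bonds in 15. Using the same acetal on all three oxygens means one final operation. The forward step must be mild enough that the freed ortho phenols do not add to the enone and the tertiary alcohol is not ionised.

**15 to 10 and 13.** The C5–C(carbonyl) bond is cut. C5 lies between two acetal oxygens that can direct a metalation, and the enone can be brought in whole, with its E geometry, at the carboxylic acid oxidation level. This splits the molecule into a ring A/dihydrofuran half and a ring B half. The forward step must metalate C5 and not C7 in the presence of the carbinol, and add once, in 1,2 fashion, to the acyl donor.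

**13 to 12 to 11.** The acetal O–C bond and then the amide C–N bond are cut, back to the acid 11, which already contains the E alkene. Forming the amide before the acetal keeps this branch to two operations; the coupling must prefer nitrogen over the free phenol.

**10 to 8.** Both C–CH3 bonds of the carbinol are cut, leaving an ester. The carbinol carbon thereby becomes a carboxyl carbon, which is what allows C2 to be delivered as a stabilised ylide. The double addition of a methyl nucleophile must outrun enolisation at C2.

**8 to 4 and 5.** C2–C3 and O1–C2 are cut together. This removes the ring and the stereocentre at once and leaves an achiral phenol and a one-carbon reagent; the forward reaction passes through 6 and 7. The demands are slow release and fast capture of 6, and enantioselection in the ring closure of 7, because the C–C bond formation creates no stereocentre.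

**4 to 3 to 2 to 1.** The C–S bond is cut (the sulfinate is a storable mask of the methide), then the benzylic C–H bond (reduction of the aldehyde), then two acetal O–C bonds. In 1 the formyl carbon is the future C3 and its hydrogen-bonded ortho phenol the future O1, so the regiochemistry of ring fusion is bought with the starting material. The forward steps must respect the acid-labile acetals and the readiness of 3 to ionise.

## Other disconnections considered

**Alternative 1:** The cut is the C4–C5 bond of ring A, so ring A is built rather than bought. In A1, methyl (5S)-5-(2-hydroxypropan-2-yl)-2-{(5E)-6-[4-(methoxymethoxy)phenyl]-2,4-dioxohex-5-en-1-yl}-4,5-dihydrofuran-3-carboxylate, a chiral dihydrofuran carries the ester carbon that becomes C4 and a 1,3-diketone chain holding C7, C6, C5 and the cinnamoyl unit. Under Mg(OMe)2 or NaOMe the methylene between the two ketones would attack the ester (Claisen-type closure of the six-membered ring); loss of methanol and enolisation would aromatise to A2, the target with its ring B phenol as MOM ether.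
- In its favour: the acyl group is placed on C5 by the connectivity of the chain, so the C5/C7 question that the chosen plan answers by directed metalation does not arise. On this point the alternative is the better plan. Ring A needs no protecting groups and only one acetal remains to be cleaved.
- Against it: the electrophile is an ester conjugated with the enol ether oxygen and should be sluggish. The chain has other ways to cyclise (through oxygen to a pyranone, aldol closure of C7 onto the cinnamoyl carbonyl, conjugate addition to the styryl ketone). A2 is a free 2',6'-dihydroxychalcone formed under base, where flavanone closure threatens.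
- Comparison: the C2 stereocentre would have to be made earlier by an unrelated asymmetric step, so on stereocontrol it is equal at best. Assembling A1 would take clearly more steps than the nine of the chosen route, so the chosen plan is ahead on step economy and on precedent for its precursor.

**Alternative 2:** The cut is C2–C3. A3, the N-tosylhydrazone of 2-[2-methyl-2-(triethylsilyloxy)propoxy]-4,6-bis(triisopropylsilyloxy)benzaldehyde, would give with base the diazo compound A4, 2-(diazomethyl)-1-[2-methyl-2-(triethylsilyloxy)propoxy]-3,5-bis(triisopropylsilyloxy)benzene. A chiral amidoporphyrin complex of divalent cobalt, [Co(Por*)], would convert A4 into a metal-bound radical at C3; 1,5-hydrogen abstraction from the OCH2 group and radical recombination would form C2–C3 and give A5, (S)-2-[2-(triethylsilyloxy)propan-2-yl]-4,6-bis(triisopropylsilyloxy)-2,3-dihydrobenzofuran.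
- In its favour: one catalytic step sets C2 with the complete carbinol skeleton in place, so no ester-to-carbinol step is needed. Radical C–H alkylation of this kind is an established entry to enantioenriched 2-substituted dihydrobenzofurans in which C2 is the only stereocentre, so on precedent for the stereochemical problem this alternative is the better one.
- Against it: the hydrogen to be abstracted sits next to a fully substituted silyloxy carbon and the diazo carbon is flanked by two ortho substituents, both of which crowd the catalyst pocket. Electron-rich aryldiazomethanes tend to form azines, and the ligand needs a multistep synthesis. The bulky silyl ethers do not direct metalation to C5, so the acyl group would need a protecting-group exchange or a halogenation whose regiochemistry is no more certain than the metalation of the chosen route.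
- Comparison: both plans close the same ring (one C–C bond here; one C–C and one C–O bond in the chosen plan) and both leave the C5 acylation for later (equal). The alternative would need about three more steps after A5 than the chosen route needs after 8.

**Alternative 3:** The cut is O1–C2, made on the complete chalcone. In A6, (E)-1-[4-(tert-butyldimethylsilyloxy)-3-{[(2R)-3,3-dimethyloxiran-2-yl]methyl}-2,6-bis(methoxymethoxy)phenyl]-3-[4-(methoxymethoxy)phenyl]prop-2-en-1-one, fluoride (CsF or Bu4NF) would unmask the oxygen on C7a. That oxygen would open the epoxide at its secondary carbon with inversion to give A7, the tri-O-MOM ether of the target. A7 is the same compound as 15, so the last step would be shared.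
- In its favour: the route is biomimetic and convergent. The acyl group is present from a C-acylated phloroglucinol onward, so C5 versus C7 is never in question (better than the chosen plan). The stereocentre derives from an asymmetric epoxidation of a trisubstituted prenyl alkene followed by a stereospecific opening, which has closer precedent than the stereocontrol asked of the chosen key step (better on this point).
- Against it: the three ring A oxygens must be differentiated (two MOM, one silyl) and the prenyl group placed on one specific carbon, which costs protecting-group steps. The epoxidation must select the prenyl alkene over the enone next to an electron-rich ring, and its enantiomeric purity caps that of the product. Opening at the tertiary carbon to a chromanol must be suppressed, and the attacking phenoxide is para to the carbonyl, hence a weak nucleophile.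
- Comparison: mechanistically both plans close the ring by a 5-exo-tet attack of the same oxygen on C2 with inversion (equal). In step count the alternative is about equal or slightly longer, and it carries the sensitive enone through more operations than the chosen plan, which introduces it in the penultimate step.

Key step: step 4

Assumption: for a methide with no substituent on its CH2 carbon the sense of induction of the urea cannot be deduced from the substituted cases; the catalyst enantiomer that favours (S)-8 is the one used.

Remark on the structures: no correction was needed, since the S descriptor of 8 maps onto the S descriptor of 16 (the ester carbon and the carbinol carbon hold the same CIP rank). Precursor 4 is kept with two MOM ethers because they tolerate the base of step 4 and later direct the metalation of step 8. The changes concern handling: a buffered sulfinate exchange in step 3, and an extra equivalent of n-BuLi in step 8 for the carbinol proton of 10.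

## Route

Step 1
Reactants: 1 2,4,6-trihydroxybenzaldehyde
Product: 2 2-hydroxy-4,6-bis(methoxymethoxy)benzaldehyde
Conditions: MOMCl (2.2 equiv), i-Pr2NEt (2.5 equiv), CH2Cl2, 0 °C to rt
Reagents that add atoms: chloromethyl methyl ether (MOMCl), COCCl
Why: O-alkylation of phenols (MOM protection); the para phenol and one ortho phenol react, while the remaining ortho phenol is held in a hydrogen bond to the formyl oxygen and is left free when MOMCl is limited to about two equivalents.

Step 2
Reactants: 2 2-hydroxy-4,6-bis(methoxymethoxy)benzaldehyde
Product: 3 2-(hydroxymethyl)-3,5-bis(methoxymethoxy)phenol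
Conditions: NaBH4 (1.0 equiv), THF–MeOH (5:1), −10 °C; pH 7 phosphate buffer; crude product used at once
Reagents that add atoms: none
Why: Borohydride reduction of an aryl aldehyde; low temperature, one equivalent of hydride and a neutral work-up are chosen so that the electron-rich hydroxybenzyl alcohol does not ionise to the methide and get reduced further or oligomerise, and the MOM ethers are inert.

Step 3
Reactants: 3 2-(hydroxymethyl)-3,5-bis(methoxymethoxy)phenol
Product: 4 3,5-bis(methoxymethoxy)-2-[(4-methylbenzenesulfonyl)methyl]phenol
Conditions: p-TolSO2Na (4 equiv), AcOH–THF–H2O (1:4:1), rt, slow addition of 3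
Reagents that add atoms: sodium p-toluenesulfinate (p-TolSO2Na), Cc1ccc(cc1)S(=O)[O-].[Na+]
Why: Acid-assisted ionisation of the hydroxybenzyl alcohol (via the methide or benzylic cation) and capture by the soft sulfur of the sulfinate gives the sulfone, the thermodynamic S-alkylation product. The three ring oxygens should allow ionisation at acetic acid strength, which MOM ethers tolerate, and the excess sulfinate with slow addition of 3 should outcompete C-alkylation of a second ring.

Step 4
Reactants: 4 3,5-bis(methoxymethoxy)-2-[(4-methylbenzenesulfonyl)methyl]phenol; 5 ethyl (dimethyl-lambda4-sulfanylidene)acetate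
Product: 8 ethyl (2S)-4,6-bis(methoxymethoxy)-2,3-dihydro-1-benzofuran-2-carboxylate, via ortho-quinone methide 6 (not isolated), via sulfonium betaine 7 (not isolated)
Conditions: 5 (2.0 equiv), Cs2CO3 (1.5 equiv), the appropriate enantiomer of C2-symmetric 1,1'-(1,2-diphenylethane-1,2-diyl)bis{3-[3,5-bis(trifluoromethyl)phenyl]urea} (10 mol %), CH2Cl2, −30 to −10 °C
Reagents that add atoms: none
Why: Proposed new method: Cs2CO3 deprotonates the phenol of 4, the phenoxide expels sulfinate and methide 6 is released slowly; the ylide carbon of 5 then adds to the exocyclic CH2 of 6 in a conjugate addition that restores aromaticity and forms C3–C2, giving betaine 7. The phenoxide of 7 displaces dimethyl sulfide at C2 in a 5-exo-tet SN2 closure that forms O1–C2 and the dihydrofuran ring. The closest known reaction type is the (4+1) annulation of ortho-quinone methides generated from 2-(sulfonylalkyl)phenols with stabilised sulfonium ylides, which chiral hydrogen-bond donors render enantioselective when the methide carbon is substituted and the C–C bond formation fixes the configuration. Here the methide carbon is unsubstituted, so C2 is the only stereocentre and is set in the ring closure: the carbon of 7 flanked by sulfonium and ester is acidic, its two epimers should interconvert by proton transfer through the excess ylide, and the urea, bound to the phenoxide and the ester carbonyl, is expected to favour closure of the (R)-betaine, which gives (S)-8 by inversion (dynamic kinetic resolution). The regiochemistry of ring fusion needs no control because O1 and C3 are the two termini of the methide. Trapping before self-condensation is secured by the two MOM-oxy donors, which stabilise 6, by the heterogeneous base, which keeps its concentration low, and by the excess of 5. Once the ring is closed the C2–H is no longer flanked by a sulfonium group and should not epimerise under carbonate at low temperature.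

Step 5
Reactants: 8 ethyl (2S)-4,6-bis(methoxymethoxy)-2,3-dihydro-1-benzofuran-2-carboxylate
Product: 10 2-[(2S)-4,6-bis(methoxymethoxy)-2,3-dihydro-1-benzofuran-2-yl]propan-2-ol, via methyl ketone 9 (not isolated)
Conditions: MeMgBr (3.0 equiv), THF, −20 to 0 °C; sat. aq. NH4Cl
Reagents that add atoms: methylmagnesium bromide (MeMgBr), C[Mg]Br
Why: Double Grignard addition to the ester through ketone 9 gives the tertiary alcohol; addition at low temperature is faster than enolisation and C2 has no beta leaving group, so the S configuration should be retained, and the MOM ethers are inert.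

Step 6
Reactants: 11 p-coumaric acid
Product: 12 (E)-3-(4-hydroxyphenyl)-N-methoxy-N-methylprop-2-enamide
Conditions: MeNH(OMe)·HCl (1.3 equiv), EDC·HCl (1.3 equiv), HOBt (0.2 equiv), Et3N (2.6 equiv), DMF, 0 °C to rt
Reagents that add atoms: N,O-dimethylhydroxylamine hydrochloride, CNOC.Cl
Why: Carbodiimide/HOBt amide coupling; the amine is far more nucleophilic than the phenol toward the active ester, so the phenol needs no protection and the E alkene is untouched.

Step 7
Reactants: 12 (E)-3-(4-hydroxyphenyl)-N-methoxy-N-methylprop-2-enamide
Product: 13 (E)-N-methoxy-3-[4-(methoxymethoxy)phenyl]-N-methylprop-2-enamide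
Conditions: MOMCl (1.5 equiv), i-Pr2NEt (2.0 equiv), CH2Cl2, 0 °C to rt
Reagents that add atoms: chloromethyl methyl ether (MOMCl), COCCl
Why: MOM protection of the phenol (O-alkylation under amine base) removes the acidic proton before the organolithium step; using the same acetal as on ring A lets one final operation free all three phenols.

Step 8
Reactants: 10 2-[(2S)-4,6-bis(methoxymethoxy)-2,3-dihydro-1-benzofuran-2-yl]propan-2-ol; 13 (E)-N-methoxy-3-[4-(methoxymethoxy)phenyl]-N-methylprop-2-enamide
Product: 15 (E)-1-[(2S)-2-(2-hydroxypropan-2-yl)-4,6-bis(methoxymethoxy)-2,3-dihydro-1-benzofuran-5-yl]-3-[4-(methoxymethoxy)phenyl]prop-2-en-1-one, via aryllithium 14 (not isolated)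
Conditions: n-BuLi (2.3 equiv), THF, −20 to 0 °C, 1 h; then 13 (1.4 equiv), −78 to −20 °C; sat. aq. NH4Cl
Reagents that add atoms: none
Why: Directed ortho-metalation followed by Weinreb ketone synthesis; the first equivalent of n-BuLi forms the lithium alkoxide and the second removes the C5 proton, which lies between two chelating MOM ethers and should be preferred over C7 (one MOM ether and the ring oxygen). The aryllithium adds 1,2 to the N-methoxy-N-methyl amide and the chelated tetrahedral adduct releases the E enone only on work-up, which prevents over-addition.

Step 9
Reactants: 15 (E)-1-[(2S)-2-(2-hydroxypropan-2-yl)-4,6-bis(methoxymethoxy)-2,3-dihydro-1-benzofuran-5-yl]-3-[4-(methoxymethoxy)phenyl]prop-2-en-1-one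
Product: 16 (E)-1-[(2S)-4,6-dihydroxy-2-(2-hydroxypropan-2-yl)-2,3-dihydro-1-benzofuran-5-yl]-3-(4-hydroxyphenyl)prop-2-en-1-one
Conditions: 3 M aq. HCl–MeOH (1:6), rt, exclusion of light; pH 6 phosphate buffer at full conversion
Reagents that add atoms: none
Why: Acid-catalysed acetal solvolysis (MOM cleavage) in methanol frees the three phenols; the two MOM groups flanking the carbonyl are activated by chelation, and room temperature is chosen to avoid oxa-Michael closure to the flavanone. The tertiary alcohol should survive because its cation is destabilised by the adjacent C–O bond, and C2 is not touched.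

## Compound list

1 | 2,4,6-trihydroxybenzaldehyde | O=Cc1c(O)cc(O)cc1O | starting material
2 | 2-hydroxy-4,6-bis(methoxymethoxy)benzaldehyde | O=Cc1c(O)cc(OCOC)cc1OCOC | intermediate
3 | 2-(hydroxymethyl)-3,5-bis(methoxymethoxy)phenol | OCc1c(O)cc(OCOC)cc1OCOC | intermediate
4 | 3,5-bis(methoxymethoxy)-2-[(4-methylbenzenesulfonyl)methyl]phenol | Cc1ccc(cc1)S(=O)(=O)Cc1c(O)cc(OCOC)cc1OCOC | intermediate
5 | ethyl (dimethyl-lambda4-sulfanylidene)acetate | CCOC(=O)C=S(C)C | starting material
6 | 3,5-bis(methoxymethoxy)-6-methylidenecyclohexa-2,4-dien-1-one (ortho-quinone methide, not isolated) | C=C1C(=O)C=C(OCOC)C=C1OCOC | intermediate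
7 | {1-ethoxy-3-[2-oxido-4,6-bis(methoxymethoxy)phenyl]-1-oxopropan-2-yl}dimethylsulfonium (betaine, epimers in equilibrium, not isolated) | CCOC(=O)C(Cc1c([O-])cc(OCOC)cc1OCOC)[S+](C)C | intermediate
8 | ethyl (2S)-4,6-bis(methoxymethoxy)-2,3-dihydro-1-benzofuran-2-carboxylate | CCOC(=O)[C@@H]1Cc2c(cc(OCOC)cc2OCOC)O1 | intermediate
9 | 1-[(2S)-4,6-bis(methoxymethoxy)-2,3-dihydro-1-benzofuran-2-yl]ethan-1-one (not isolated) | CC(=O)[C@@H]1Cc2c(cc(OCOC)cc2OCOC)O1 | intermediate
10 | 2-[(2S)-4,6-bis(methoxymethoxy)-2,3-dihydro-1-benzofuran-2-yl]propan-2-ol | CC(C)(O)[C@@H]1Cc2c(cc(OCOC)cc2OCOC)O1 | intermediate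
11 | p-coumaric acid, (E)-3-(4-hydroxyphenyl)prop-2-enoic acid | O=C(O)/C=C/c1ccc(O)cc1 | starting material
12 | (E)-3-(4-hydroxyphenyl)-N-methoxy-N-methylprop-2-enamide | CON(C)C(=O)/C=C/c1ccc(O)cc1 | intermediate
13 | (E)-N-methoxy-3-[4-(methoxymethoxy)phenyl]-N-methylprop-2-enamide | CON(C)C(=O)/C=C/c1ccc(OCOC)cc1 | intermediate
14 | lithium 2-[(2S)-5-lithio-4,6-bis(methoxymethoxy)-2,3-dihydro-1-benzofuran-2-yl]propan-2-olate (not isolated) | [Li]OC(C)(C)[C@@H]1Cc2c(cc(OCOC)c([Li])c2OCOC)O1 | intermediate
15 | (E)-1-[(2S)-2-(2-hydroxypropan-2-yl)-4,6-bis(methoxymethoxy)-2,3-dihydro-1-benzofuran-5-yl]-3-[4-(methoxymethoxy)phenyl]prop-2-en-1-one | CC(C)(O)[C@@H]1Cc2c(cc(OCOC)c(C(=O)/C=C/c3ccc(OCOC)cc3)c2OCOC)O1 | intermediate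
16 | (E)-1-[(2S)-4,6-dihydroxy-2-(2-hydroxypropan-2-yl)-2,3-dihydro-1-benzofuran-5-yl]-3-(4-hydroxyphenyl)prop-2-en-1-one | CC(C)(O)[C@@H]1Cc2c(cc(O)c(C(=O)/C=C/c3ccc(O)cc3)c2O)O1 | target

## Step count and least certain steps

Total step count: 9. Longest linear sequence: 7 steps (steps 1, 2, 3, 4, 5, 8 and 9); the two-step branch to 13 (steps 6 and 7) joins at step 8.

**Step 4 (key step, proposed new method).** The most likely failure is weak enantioselection in the ring-closing displacement. Without a substituent on C3 the urea may bind both epimers of the betaine about equally, or closure may be faster than their interconversion, and an uncatalysed background closure can erode the result further. Self-condensation of the methide is the second risk. The fallback uses known chemistry and sets out from 4 and 5. Cs2CO3 in CH2Cl2 at rt without the urea should give racemic ethyl 4,6-bis(methoxymethoxy)-2,3-dihydro-1-benzofuran-2-carboxylate F1. LiOH in THF–H2O would then give racemic 4,6-bis(methoxymethoxy)-2,3-dihydro-1-benzofuran-2-carboxylic acid F2. Crystallisation of its salt with (S)- or (R)-1-phenylethylamine, whichever deposits the salt of the S acid, and liberation with aqueous citric acid would give (2S)-4,6-bis(methoxymethoxy)-2,3-dihydro-1-benzofuran-2-carboxylic acid F3. Esterification with iodoethane and K2CO3 in DMF returns to the route at 8.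

**Step 3.** The most likely failure is premature ionisation of 3 followed by C-alkylation of one electron-rich ring by the methide of another (oligomerisation), or partial loss of MOM groups if the acidity has to be raised to drive the exchange. The fallback sets out from 3 and forms the C–S bond under neutral conditions with a better nucleophile. Warming 3 with 4-methylbenzenethiol (3 equiv) in EtOH–H2O at 60 °C should give 3,5-bis(methoxymethoxy)-2-{[(4-methylphenyl)sulfanyl]methyl}phenol F4 by thia-Michael capture of the thermally formed methide. Oxidation of the sulfide with H2O2 and catalytic Na2WO4 in MeOH then returns to the route at 4.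

**Step 8.** The most likely failure is metalation at C7, steered by the ring oxygen and the neighbouring lithium alkoxide, in competition with C5. Conjugate addition of the hindered aryllithium to the cinnamoyl amide is a second possibility. The fallback sets out from 10.
- TESOTf and 2,6-lutidine would give triethyl({2-[(2S)-4,6-bis(methoxymethoxy)-2,3-dihydro-1-benzofuran-2-yl]propan-2-yl}oxy)silane F5. This removes the alkoxide and screens O1.
- Metalation with n-BuLi (1.2 equiv) in THF and trapping with N-methoxy-N-methylacetamide would give 1-[(2S)-4,6-bis(methoxymethoxy)-2-{2-[(triethylsilyl)oxy]propan-2-yl}-2,3-dihydro-1-benzofuran-5-yl]ethan-1-one F6.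
- Claisen–Schmidt condensation of F6 with commercial 4-(methoxymethoxy)benzaldehyde (KOH, EtOH, rt) would build the enone without any conjugate acceptor being present during C–C bond formation at C5. It would give (E)-1-[(2S)-4,6-bis(methoxymethoxy)-2-{2-[(triethylsilyl)oxy]propan-2-yl}-2,3-dihydro-1-benzofuran-5-yl]-3-[4-(methoxymethoxy)phenyl]prop-2-en-1-one F7.
- The conditions of step 9 would remove the silyl ether together with the acetals and return to the route at 16.

**Step 9.** The most likely failure is oxa-Michael closure of a freed ortho phenol onto the enone (flavanone formation), or ionisation of the tertiary alcohol, during protic acid solvolysis. The fallback sets out from 15 and avoids protic acid. TMSOTf with 2,2'-bipyridyl in CH3CN at 0 °C should exchange the aryl MOM ethers for aryl trimethylsilyl ethers and silylate the carbinol. This would give (E)-1-[(2S)-4,6-bis(trimethylsilyloxy)-2-{2-[(trimethylsilyl)oxy]propan-2-yl}-2,3-dihydro-1-benzofuran-5-yl]-3-[4-(trimethylsilyloxy)phenyl]prop-2-en-1-one F8. Water followed by brief AcOH–THF–H2O at rt would hydrolyse the silyl ethers and return to the route at 16.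

## Further compounds

F1 | step 4 | racemic ethyl 4,6-bis(methoxymethoxy)-2,3-dihydro-1-benzofuran-2-carboxylate | CCOC(=O)C1Cc2c(cc(OCOC)cc2OCOC)O1
F2 | step 4 | racemic 4,6-bis(methoxymethoxy)-2,3-dihydro-1-benzofuran-2-carboxylic acid | OC(=O)C1Cc2c(cc(OCOC)cc2OCOC)O1
F3 | step 4 | (2S)-4,6-bis(methoxymethoxy)-2,3-dihydro-1-benzofuran-2-carboxylic acid | OC(=O)[C@@H]1Cc2c(cc(OCOC)cc2OCOC)O1
F4 | step 3 | 3,5-bis(methoxymethoxy)-2-{[(4-methylphenyl)sulfanyl]methyl}phenol | Cc1ccc(cc1)SCc1c(O)cc(OCOC)cc1OCOC
F5 | step 8 | triethyl({2-[(2S)-4,6-bis(methoxymethoxy)-2,3-dihydro-1-benzofuran-2-yl]propan-2-yl}oxy)silane | CC[Si](CC)(CC)OC(C)(C)[C@@H]1Cc2c(cc(OCOC)cc2OCOC)O1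
F6 | step 8 | 1-[(2S)-4,6-bis(methoxymethoxy)-2-{2-[(triethylsilyl)oxy]propan-2-yl}-2,3-dihydro-1-benzofuran-5-yl]ethan-1-one | CC[Si](CC)(CC)OC(C)(C)[C@@H]1Cc2c(cc(OCOC)c(C(C)=O)c2OCOC)O1
F7 | step 8 | (E)-1-[(2S)-4,6-bis(methoxymethoxy)-2-{2-[(triethylsilyl)oxy]propan-2-yl}-2,3-dihydro-1-benzofuran-5-yl]-3-[4-(methoxymethoxy)phenyl]prop-2-en-1-one | CC[Si](CC)(CC)OC(C)(C)[C@@H]1Cc2c(cc(OCOC)c(C(=O)/C=C/c3ccc(OCOC)cc3)c2OCOC)O1
F8 | step 9 | (E)-1-[(2S)-4,6-bis(trimethylsilyloxy)-2-{2-[(trimethylsilyl)oxy]propan-2-yl}-2,3-dihydro-1-benzofuran-5-yl]-3-[4-(trimethylsilyloxy)phenyl]prop-2-en-1-one | C[Si](C)(C)OC(C)(C)[C@@H]1Cc2c(cc(O[Si](C)(C)C)c(C(=O)/C=C/c3ccc(O[Si](C)(C)C)cc3)c2O[Si](C)(C)C)O1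
A1 | alternative 1 | methyl (5S)-5-(2-hydroxypropan-2-yl)-2-{(5E)-6-[4-(methoxymethoxy)phenyl]-2,4-dioxohex-5-en-1-yl}-4,5-dihydrofuran-3-carboxylate | CC(C)(O)[C@@H]1CC(C(=O)OC)=C(CC(=O)CC(=O)/C=C/c2ccc(OCOC)cc2)O1
A2 | alternative 1 | (E)-1-[(2S)-4,6-dihydroxy-2-(2-hydroxypropan-2-yl)-2,3-dihydro-1-benzofuran-5-yl]-3-[4-(methoxymethoxy)phenyl]prop-2-en-1-one | CC(C)(O)[C@@H]1Cc2c(cc(O)c(C(=O)/C=C/c3ccc(OCOC)cc3)c2O)O1
A3 | alternative 2 | N'-[(E)-{2-[2-methyl-2-(triethylsilyloxy)propoxy]-4,6-bis(triisopropylsilyloxy)phenyl}methylidene]-4-methylbenzenesulfonohydrazide | Cc1ccc(cc1)S(=O)(=O)N/N=C/c1c(OCC(C)(C)O[Si](CC)(CC)CC)cc(O[Si](C(C)C)(C(C)C)C(C)C)cc1O[Si](C(C)C)(C(C)C)C(C)C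
A4 | alternative 2 | 2-(diazomethyl)-1-[2-methyl-2-(triethylsilyloxy)propoxy]-3,5-bis(triisopropylsilyloxy)benzene | [N-]=[N+]=Cc1c(OCC(C)(C)O[Si](CC)(CC)CC)cc(O[Si](C(C)C)(C(C)C)C(C)C)cc1O[Si](C(C)C)(C(C)C)C(C)C
A5 | alternative 2 | (S)-2-[2-(triethylsilyloxy)propan-2-yl]-4,6-bis(triisopropylsilyloxy)-2,3-dihydrobenzofuran | CC(C)(O[Si](CC)(CC)CC)[C@@H]1Cc2c(cc(O[Si](C(C)C)(C(C)C)C(C)C)cc2O[Si](C(C)C)(C(C)C)C(C)C)O1
A6 | alternative 3 | (E)-1-[4-(tert-butyldimethylsilyloxy)-3-{[(2R)-3,3-dimethyloxiran-2-yl]methyl}-2,6-bis(methoxymethoxy)phenyl]-3-[4-(methoxymethoxy)phenyl]prop-2-en-1-one | CC1(C)O[C@@H]1Cc1c(O[Si](C)(C)C(C)(C)C)cc(OCOC)c(C(=O)/C=C/c2ccc(OCOC)cc2)c1OCOC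
A7 | alternative 3 | (E)-1-[(2S)-2-(2-hydroxypropan-2-yl)-4,6-bis(methoxymethoxy)-2,3-dihydro-1-benzofuran-5-yl]-3-[4-(methoxymethoxy)phenyl]prop-2-en-1-one (identical with 15) | CC(C)(O)[C@@H]1Cc2c(cc(OCOC)c(C(=O)/C=C/c3ccc(OCOC)cc3)c2OCOC)O1
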